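Plateaus that look alike tempt me to multiply one percentage by each charge.

| flask | G | remark | time |
|---|---|---|---|
| south-west | 0.065 M | run made earlier |  |
| east | 0.088 M | run made earlier |  |
| south-east | 0.11 M | run made earlier |  |
| maple | 0.060 M |  | 2.5 min |
| cedar | 0.080 M |  | 2.5 min |
| birch | 0.12 M |  | 2.5 min |

| south-west: time / s | south-west: E / % | east: time / s | east: E / % | south-east: time / s | south-east: E / % |
|---|---|---|---|---|---|
| 20.0 | 30.7 | 10.0 | 18.8 | 10.0 | 17.4 |
| 40.0 | 37.1 | 15.0 | 24.6 | 25.0 | 31.0 |
| 60.0 | 39.1 | 30.0 | 35.4 | 50.0 | 35.4 |
| 80.0 | 38.4 | 60.0 | 38.0 | 80.0 | 36.1 |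
| 120 | 39.1 | 120 | 39.0 | 120 | 38.1 |

(readings scatter by 0.5 percentage points)

- "hardly changes" means that all values lie within two and a half points (for a concentration: within two and a half percent of the largest)

1. [E] at the end for maple, cedar, birch, in this order
2. how that number moves from the first to the last of them (rises, then falls / falls all the way / rises all the way / hardly changes / falls, then rises)

Does each flask arrive at its plateau in time? The south-east run shows E at 17.4% after 10.0 s, about half of its last reading. The asked 2.5 min is 15.0 times that time, so I take each end value as a plateau.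

Is the plateau really one percentage? I average the readings from 60.0 s on: south-west 38.9%, east 38.5%, south-east 37.1%. South-west stands 1.8 percentage points above south-east, against a scatter of 0.5 points per reading.

So I work in powers of ten. I define the plateau order n, an apparent order: the change in log10 of plateau [E] per unit change in log10 of the charge, 0.912 between south-west and south-east. An n of one means a constant percentage. This n is a reading, and the south-east readings behind it differ by 2 points.

What stands at the end? Scaling south-west by n, I commit to 0.0235 M for maple, 0.0305 M for cedar and 0.0442 M for birch. My row rises all the way, and birch is 1.88 times maple.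

The forecast gives 0.0234 M, 0.0312 M and 0.0465 M, rises all the way, holding that the plateau “doesn't depend on the charge”, and its birch lies above mine.

The flasks give 0.0240 M, 0.0309 M and 0.0432 M: rises all the way.

    G + Q → X (k = 1.76 M⁻¹ s⁻¹)
    G → L (k = 0.282 s⁻¹)
    Q → E (k = 0.0749 s⁻¹)
    L → J (k = 0.0145 s⁻¹)
    G → Q (k = 0.255 s⁻¹)
    L → D (k = 0.0278 s⁻¹)
    Q → Z (k = 0.00408 s⁻¹)

At 2.50 min, maple holds E at 40.0% and X at 7.19%, while birch holds E at 36.0% and X at 12.9%, each X counted as the two G it holds. Starting from maple's 0.0240 M, n gives cedar 0.0312 M, where the flask stands at 0.0309 M, and birch 0.0451 M, where the flask stands at 0.0432 M.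

(The runs are simulated on assumed constants.)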